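**Strategy.** The flavanone is cut back to a flavone whose ring C is made from an aryne. On ring A the ring oxygen O1 sits on C8a and the C4 carbonyl carbon on the adjacent C4a, flanked by the C5 oxygen: the ortho oxygen/acyl pattern that a 3-alkoxybenzyne accepts regioselectively. In one flask a fluoride-released aryne inserts into the C–O bond of phenylpropiolic acid (C8a–O1, C4a–C4) and the hydroxyaryl ynone closes O1–C2. The precursor is a 3-(methoxymethoxy)-2-(trimethylsilyl)phenyl triflate already carrying the complete bicyclic lactone as benzylic ether on the future C7 oxygen, attached by Mitsunobu inversion; asymmetric CuH reduction and MOM removal finish the synthesis.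

Key step: step 14

Abbreviation used in names: Lac = (S)-[(3aR,5S,6aR)-2-oxohexahydrofuro[3,2-b]furan-5-yl](phenyl)methyl; LacO– is its benzylic ether.

Assumption: (S)-DTBM-SEGPHOS is taken to deliver hydride to the Re face of C2 (2S product); if a test run shows the opposite sense, the commercial (R)-ligand is used instead.

**Ring A fragment**

Step 1
Reactants: 1 resorcinol
Product: 2 3-(methoxymethoxy)phenol
Conditions: NaH (1.0 equiv), MOMCl (1.0 equiv), DMF, 0 °C to rt; resorcinol in threefold excess
Reagents that add atoms: chloromethyl methyl ether, COCCl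
Why: Williamson-type O-alkylation of the monosodium phenoxide, in which the excess of the cheap symmetric diol should bias the statistical outcome toward the mono-ether and the unreacted diol is washed out with water.

Step 2
Reactants: 2 3-(methoxymethoxy)phenol
Product: 3 3-(methoxymethoxy)phenyl isopropylcarbamate
Conditions: i-PrNCO (1.3 equiv), Et3N (0.2 equiv), CH2Cl2, rt
Reagents that add atoms: isopropyl isocyanate, CC(C)N=C=O
Why: Amine-catalysed addition of the phenol to the isocyanate (carbamoylation) installs a directing group that can later be removed under mild base.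

Step 3
Reactants: 3 3-(methoxymethoxy)phenyl isopropylcarbamate
Product: 6 3-(methoxymethoxy)-2-(trimethylsilyl)phenyl isopropylcarbamate, via N-silyl carbamate 4 (not isolated), via C-silylated N-silyl carbamate 5 (not isolated)
Conditions: TBSOTf (1.1 equiv), TMEDA (1.1 equiv), Et2O, 0 °C to rt; TMEDA (2 equiv), n-BuLi (2 equiv), −78 °C; TMSCl (3 equiv), −78 °C to rt; sat. aq NH4Cl
Reagents that add atoms: chlorotrimethylsilane, C[Si](C)(C)Cl
Why: Directed ortho-metalation after transient N-silylation of the N–H: the only C–H flanked by both directing groups (carbamate and MOM ether) is lithiated and silylated, and the labile N–Si bond is hydrolysed on work-up.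

Step 4
Reactants: 6 3-(methoxymethoxy)-2-(trimethylsilyl)phenyl isopropylcarbamate
Product: 8 3-(methoxymethoxy)-2-(trimethylsilyl)phenyl trifluoromethanesulfonate, via silyl phenol 7 (not isolated)
Conditions: DBU (1.5 equiv), Et2NH (1.25 equiv), MeCN, 40 °C; then PhNTf2 (1.5 equiv), rt
Reagents that add atoms: N-phenylbis(trifluoromethanesulfonimide), O=S(=O)(N(c1ccccc1)S(=O)(=O)C(F)(F)F)C(F)(F)F
Why: E1cB cleavage of the N-monoalkyl carbamate (the aryloxide leaves and Et2NH traps the isocyanate as a urea) followed by O-sulfonylation of the phenoxide in the same flask, a carbamate-to-triflate exchange that spares the aryl silane and the MOM ether.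

Step 5
Reactants: 8 3-(methoxymethoxy)-2-(trimethylsilyl)phenyl trifluoromethanesulfonate
Product: 9 3-(methoxymethoxy)-5-(4,4,5,5-tetramethyl-1,3,2-dioxaborolan-2-yl)-2-(trimethylsilyl)phenyl trifluoromethanesulfonate
Conditions: [Ir(OMe)(cod)]2 (2 mol%), dtbpy (4 mol%), B2pin2 (1.0 equiv), cyclohexane, 70 °C
Reagents that add atoms: bis(pinacolato)diboron, CC1(C)OB(OC1(C)C)B1OC(C)(C)C(C)(C)O1
Why: Sterically governed iridium-catalysed aromatic C–H borylation, which in this 1,2,3-trisubstituted ring can only reach the C5–H that has no ortho neighbour and tolerates the silyl triflate pair.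

Step 6
Reactants: 9 the aryl pinacolboronate
Product: 10 5-hydroxy-3-(methoxymethoxy)-2-(trimethylsilyl)phenyl trifluoromethanesulfonate
Conditions: NaBO3·4H2O (3 equiv), THF/H2O 1:1, rt
Reagents that add atoms: sodium perborate tetrahydrate (NaBO3·4H2O), [Na+].[Na+].O[B-]1(O)OO[B-](O)(O)OO1
Why: Oxidation of the aryl boronate (1,2-aryl shift from boron to oxygen, then hydrolysis) under mildly basic perborate conditions that should leave the triflate, the aryl silane and the MOM ether untouched.

**Lactone fragment**

Step 7
Reactants: 11 methyl (R)-mandelate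
Product: 12 methyl (R)-2-[(tert-butyldimethylsilyl)oxy]-2-phenylacetate
Conditions: TBSCl (1.2 equiv), imidazole (2 equiv), DMF, rt
Reagents that add atoms: tert-butyldimethylsilyl chloride, CC(C)(C)[Si](C)(C)Cl
Why: Imidazole-promoted O-silylation gives a bulky, non-chelating ether, which the stereochemical course of step 9 requires.

Step 8
Reactants: 12 methyl (R)-2-[(tert-butyldimethylsilyl)oxy]-2-phenylacetate
Product: 13 (R)-2-[(tert-butyldimethylsilyl)oxy]-2-phenylacetaldehyde
Conditions: i-Bu2AlH (DIBAL-H, 1.1 equiv), CH2Cl2, −78 °C; aq potassium sodium tartrate; used crude and cold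
Reagents that add atoms: none
Why: Partial ester reduction, in which the tetrahedral aluminium hemiacetal persists at −78 °C and releases the aldehyde only on work-up; immediate use without chromatography guards the enolisable α-aryl centre against racemisation.

Step 9
Reactants: 13 (R)-2-[(tert-butyldimethylsilyl)oxy]-2-phenylacetaldehyde
Product: 14 (5S,6R)-6-[(tert-butyldimethylsilyl)oxy]-5-hydroxy-6-phenylhex-1-en-3-one
Conditions: CH2=C(OSiMe3)CH=CH2 (1.5 equiv), BF3·OEt2 (1.1 equiv), CH2Cl2, −78 °C; aq NaHCO3
Reagents that add atoms: 2-(trimethylsilyloxy)buta-1,3-diene, C=CC(=C)O[Si](C)(C)C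
Why: Mukaiyama aldol addition of the enol-ether terminus to the BF3-activated aldehyde; with a monodentate Lewis acid and a silyl ether no chelate can form, so the polar Felkin–Anh (Cornforth) transition state should give the 5,6-anti adduct and thereby set the 5S centre.

Step 10
Reactants: 14 the β-hydroxy vinyl ketone
Product: 16 (3R,5S,6R)-6-[(tert-butyldimethylsilyl)oxy]-6-phenylhex-1-ene-3,5-diol, via diethylborinate chelate 15 (not isolated)
Conditions: Et2BOMe (1.1 equiv), THF/MeOH 4:1, −78 °C; NaBH4 (1.2 equiv), −78 °C; then MeOH co-evaporation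
Reagents that add atoms: none
Why: Narasaka–Prasad reduction, in which the six-membered boron chelate of the β-hydroxy ketone takes external hydride in 1,2-fashion on its less hindered face to give the 1,3-syn diol, setting the 3R carbinol from the 5S one.

Step 11
Reactants: 16 the syn-ene-diol
Product: 17 (3aR,5S,6aR)-5-{(R)-[(tert-butyldimethylsilyl)oxy](phenyl)methyl}tetrahydrofuro[3,2-b]furan-2(3H)-one
Conditions: PdCl2 (10 mol%), CuCl2 (3 equiv), NaOAc (3 equiv), CO (1 atm), AcOH, rt
Reagents that add atoms: carbon monoxide, [C-]#[O+]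
Why: Palladium-catalysed oxycarbonylative bicyclisation of a pent-4-ene-1,3-diol: 5-exo oxypalladation by the C5 hydroxyl, CO insertion and lactonisation by the allylic C3 hydroxyl can only end in the cis-fused lactone, so the new 3a centre is dictated by the C3 carbinol, while CuCl2 returns zerovalent palladium to divalent palladium.

Step 12
Reactants: 17 the silyl-protected lactone
Product: 18 (3aR,5S,6aR)-5-[(R)-hydroxy(phenyl)methyl]tetrahydrofuro[3,2-b]furan-2(3H)-one
Conditions: HF·pyridine, THF/pyridine, 0 °C to rt
Reagents that add atoms: none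
Why: Fluoride desilylation under acidic, non-basic conditions avoids enolate-driven β-elimination of the β-alkoxy lactone.

**Union, key step and end game**

Step 13
Reactants: 10 5-hydroxy-3-(methoxymethoxy)-2-(trimethylsilyl)phenyl trifluoromethanesulfonate; 18 the (R)-hydroxy lactone
Product: 19 5-(LacO)-3-(methoxymethoxy)-2-(trimethylsilyl)phenyl trifluoromethanesulfonate
Conditions: PPh3 (1.5 equiv), DIAD (1.5 equiv), THF, 0 °C to rt
Reagents that add atoms: none
Why: Mitsunobu etherification, in which the acidic, triflate-bearing phenol displaces the alkoxyphosphonium by SN2 with inversion and converts the R carbinol into the S aryl ether under neutral conditions that harm neither the lactone nor the silyl triflate.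

Step 14
Reactants: 19 the silylaryl triflate carrying the lactone ether; 20 phenylpropiolic acid
Product: 23 7-(LacO)-5-(methoxymethoxy)-2-phenyl-4H-chromen-4-one, via aryne 21 (not isolated), via hydroxyaryl ynone 22 (not isolated)
Conditions: CsF (5 equiv), 20 (2.5 equiv), THF, 125 °C, sealed tube
Reagents that add atoms: none
Why: CsF strips the trimethylsilyl group while triflate leaves, giving the 3-alkoxy aryne 21; caesium phenylpropiolate adds through oxygen to the aryne carbon remote from the MOM ether (future C8a), the aryl anion thus placed on C4a adds to the neighbouring ester carbonyl in a four-centre acyl shift, and opening of the benzoxetene alkoxide cleaves the acyl C–O bond to leave the phenoxide of ynone 22. The closest known reaction is the insertion of arynes into the C–O bond of carboxylic acids to give ortho-hydroxyaryl ketones, including the direct formation of flavones from arylpropiolic acids. Ring C then closes by 6-endo-dig conjugate addition of the C8a phenoxide to the ynone β-carbon (O1–C2), so three skeletal bonds (C8a–O1, C4a–C4, O1–C2) and one ring form in one flask. No stereocentre is created, and since the flavone is planar at C2 the heat needed for the acyl shift has nothing on ring C to erode. The step needs oxygen on C8a and not on C4a, which the inductively withdrawing C5 oxygen beside the aryne secures by stabilising the developing carbanion at C4a (the more remote C7 ether has little say); it also needs C-acylation to outrun protonation of the aryl anion, helped by the aprotic medium, excess caesium carboxylate and high temperature, and 6-endo over 5-exo closure, which free phenoxide in an aprotic solvent favours.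

Step 15
Reactants: 23 the flavone
Product: 25 (2S)-7-(LacO)-5-(methoxymethoxy)-2-phenyl-2,3-dihydro-4H-chromen-4-one, via silyl enol ether 24 (not isolated)
Conditions: Cu(OAc)2·H2O (5 mol%), (S)-DTBM-SEGPHOS (5.5 mol%), (EtO)2MeSiH (3 equiv), toluene, 0 °C to rt; then aq NH4Cl, THF, rt
Reagents that add atoms: none
Why: Copper hydride catalysed asymmetric conjugate reduction as known for chromones: the bisphosphine-bound CuH should deliver hydride to the Re face of C2 under catalyst control to set 2S, and the enolate is held as a silyl enol ether (shielding C4=O from 1,2-reduction) until mild hydrolysis.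

Step 16
Reactants: 25 the MOM-protected flavanone
Product: 26 (2S)-5-hydroxy-7-(LacO)-2-phenyl-2,3-dihydro-4H-chromen-4-one (target)
Conditions: 2 M aq HCl, THF, 40 °C
Reagents that add atoms: none
Why: Acid-catalysed acetal hydrolysis of the MOM ether, eased by the peri carbonyl that then hydrogen-bonds the freed 5-OH; the γ-lactone, the benzylic aryl ether and the C2 centre (labile only to base) should be stable to dilute acid.

**Compound list**

1 | resorcinol | Oc1cccc(O)c1 | starting material
2 | 3-(methoxymethoxy)phenol | COCOc1cccc(O)c1 | intermediate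
3 | 3-(methoxymethoxy)phenyl isopropylcarbamate | COCOc1cccc(OC(=O)NC(C)C)c1 | intermediate
4 | 3-(methoxymethoxy)phenyl N-(tert-butyldimethylsilyl)-N-isopropylcarbamate (formed in the flask) | COCOc1cccc(OC(=O)N(C(C)C)[Si](C)(C)C(C)(C)C)c1 | intermediate
5 | 3-(methoxymethoxy)-2-(trimethylsilyl)phenyl N-(tert-butyldimethylsilyl)-N-isopropylcarbamate (formed in the flask) | COCOc1cccc(OC(=O)N(C(C)C)[Si](C)(C)C(C)(C)C)c1[Si](C)(C)C | intermediate
6 | 3-(methoxymethoxy)-2-(trimethylsilyl)phenyl isopropylcarbamate | COCOc1cccc(OC(=O)NC(C)C)c1[Si](C)(C)C | intermediate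
7 | 3-(methoxymethoxy)-2-(trimethylsilyl)phenol (formed in the flask) | COCOc1cccc(O)c1[Si](C)(C)C | intermediate
8 | 3-(methoxymethoxy)-2-(trimethylsilyl)phenyl trifluoromethanesulfonate | COCOc1cccc(OS(=O)(=O)C(F)(F)F)c1[Si](C)(C)C | intermediate
9 | 3-(methoxymethoxy)-5-(4,4,5,5-tetramethyl-1,3,2-dioxaborolan-2-yl)-2-(trimethylsilyl)phenyl trifluoromethanesulfonate | COCOc1cc(B2OC(C)(C)C(C)(C)O2)cc(OS(=O)(=O)C(F)(F)F)c1[Si](C)(C)C | intermediate
10 | 5-hydroxy-3-(methoxymethoxy)-2-(trimethylsilyl)phenyl trifluoromethanesulfonate | COCOc1cc(O)cc(OS(=O)(=O)C(F)(F)F)c1[Si](C)(C)C | intermediate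
11 | methyl (R)-mandelate | COC(=O)[C@H](O)c1ccccc1 | starting material
12 | methyl (R)-2-[(tert-butyldimethylsilyl)oxy]-2-phenylacetate | COC(=O)[C@H](O[Si](C)(C)C(C)(C)C)c1ccccc1 | intermediate
13 | (R)-2-[(tert-butyldimethylsilyl)oxy]-2-phenylacetaldehyde | O=C[C@H](O[Si](C)(C)C(C)(C)C)c1ccccc1 | intermediate
14 | (5S,6R)-6-[(tert-butyldimethylsilyl)oxy]-5-hydroxy-6-phenylhex-1-en-3-one | C=CC(=O)C[C@H](O)[C@H](O[Si](C)(C)C(C)(C)C)c1ccccc1 | intermediate
15 | O-diethylboryl chelate of 14 (formed in the flask) | C=CC(=O)C[C@H](OB(CC)CC)[C@H](O[Si](C)(C)C(C)(C)C)c1ccccc1 | intermediate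
16 | (3R,5S,6R)-6-[(tert-butyldimethylsilyl)oxy]-6-phenylhex-1-ene-3,5-diol | C=C[C@H](O)C[C@H](O)[C@H](O[Si](C)(C)C(C)(C)C)c1ccccc1 | intermediate
17 | (3aR,5S,6aR)-5-{(R)-[(tert-butyldimethylsilyl)oxy](phenyl)methyl}tetrahydrofuro[3,2-b]furan-2(3H)-one | O=C1C[C@H]2O[C@H]([C@H](O[Si](C)(C)C(C)(C)C)c3ccccc3)C[C@H]2O1 | intermediate
18 | (3aR,5S,6aR)-5-[(R)-hydroxy(phenyl)methyl]tetrahydrofuro[3,2-b]furan-2(3H)-one | O=C1C[C@H]2O[C@H]([C@H](O)c3ccccc3)C[C@H]2O1 | intermediate
19 | 3-(methoxymethoxy)-5-{(S)-[(3aR,5S,6aR)-2-oxohexahydrofuro[3,2-b]furan-5-yl](phenyl)methoxy}-2-(trimethylsilyl)phenyl trifluoromethanesulfonate | O=C1C[C@H]2O[C@H]([C@@H](Oc3cc(OCOC)c([Si](C)(C)C)c(OS(=O)(=O)C(F)(F)F)c3)c3ccccc3)C[C@H]2O1 | intermediate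
20 | phenylpropiolic acid | OC(=O)C#Cc1ccccc1 | starting material
21 | 1,2-didehydro-3-(methoxymethoxy)-5-{(S)-[(3aR,5S,6aR)-2-oxohexahydrofuro[3,2-b]furan-5-yl](phenyl)methoxy}benzene (aryne, formed in the flask) | O=C1C[C@H]2O[C@H]([C@@H](OC3=CC#CC(OCOC)=C3)c3ccccc3)C[C@H]2O1 | intermediate
22 | 1-[2-hydroxy-6-(methoxymethoxy)-4-{(S)-[(3aR,5S,6aR)-2-oxohexahydrofuro[3,2-b]furan-5-yl](phenyl)methoxy}phenyl]-3-phenylprop-2-yn-1-one (formed in the flask) | O=C1C[C@H]2O[C@H]([C@@H](Oc3cc(OCOC)c(C(=O)C#Cc4ccccc4)c(O)c3)c3ccccc3)C[C@H]2O1 | intermediate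
23 | 5-(methoxymethoxy)-7-{(S)-[(3aR,5S,6aR)-2-oxohexahydrofuro[3,2-b]furan-5-yl](phenyl)methoxy}-2-phenyl-4H-chromen-4-one | O=C1C[C@H]2O[C@H]([C@@H](Oc3cc(OCOC)c4c(c3)OC(c3ccccc3)=CC4=O)c3ccccc3)C[C@H]2O1 | intermediate
24 | (2S)-4-{[diethoxy(methyl)silyl]oxy}-5-(methoxymethoxy)-7-{(S)-[(3aR,5S,6aR)-2-oxohexahydrofuro[3,2-b]furan-5-yl](phenyl)methoxy}-2-phenyl-2H-chromene (formed in the flask) | O=C1C[C@H]2O[C@H]([C@@H](Oc3cc(OCOC)c4c(c3)O[C@H](c3ccccc3)C=C4O[Si](C)(OCC)OCC)c3ccccc3)C[C@H]2O1 | intermediate
25 | (2S)-5-(methoxymethoxy)-7-{(S)-[(3aR,5S,6aR)-2-oxohexahydrofuro[3,2-b]furan-5-yl](phenyl)methoxy}-2-phenyl-2,3-dihydro-4H-chromen-4-one | O=C1C[C@H]2O[C@H]([C@@H](Oc3cc(OCOC)c4c(c3)O[C@H](c3ccccc3)CC4=O)c3ccccc3)C[C@H]2O1 | intermediate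
26 | (2S)-5-hydroxy-7-{(S)-[(3aR,5S,6aR)-2-oxohexahydrofuro[3,2-b]furan-5-yl](phenyl)methoxy}-2-phenyl-2,3-dihydro-4H-chromen-4-one | O=C1C[C@H]2O[C@H]([C@@H](Oc3cc(O)c4c(c3)O[C@H](c3ccccc3)CC4=O)c3ccccc3)C[C@H]2O1 | target

**Step count.** Total: 16 steps. Longest linear sequence: 10 steps (steps 1–6 then 13–16 from resorcinol; the branch from methyl (R)-mandelate, steps 7–12 then 13–16, is equally long).

**Steps most likely to fail**

1. Step 14. The aryl anion may be protonated before the acyl shift, leaving simple O-arylation. The alkynoic acid may decarboxylate at 125 °C. Hot fluoride may also open or epimerise the β-alkoxy lactone through its enolate. Fallback, setting out from 19 and returning at 23: the same aryne is released at room temperature with CsF in DMF, where it inserts into the formamide C=O bond with the same regiochemistry and, after aqueous hydrolysis, should give the salicylaldehyde F1. Addition of PhC≡CMgBr (2.2 equiv, THF, −78 °C; the aldehyde reacts well ahead of the lactone) gives the propargylic alcohol F2 as a mixture of carbinol epimers. MnO2 in CH2Cl2 oxidises it to ynone 22, which K2CO3 in acetone cyclises to flavone 23.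

2. Step 15. Hydride transfer to the doubly substituted, oxygen-stabilised β-carbon next to the peri MOM ether may be sluggish, facial selectivity may be poor, or the ketone may be over-reduced once released. Fallback, setting out from 23 and returning at 25: asymmetric hydrogenation with the catalyst preformed from [Ru(cod)(2-methylallyl)2], a chiral C2-symmetric imidazolinium tetrafluoroborate and KOt-Bu, under H2 pressure in hexane/t-AmOH, a method established for flavones. It reduces C2=C3 and in part C4=O, giving 25 together with the cis flavan-4-ol F3. MnO2 oxidation of the benzylic alcohol in the mixture converges on 25.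

3. Step 13. SN2 displacement at the hindered benzylic carbon next to the ring oxygen may be slow, letting elimination or partial ionisation (loss of stereochemical fidelity) compete. Fallback, setting out from 18 and returning at 19: the alcohol is first converted into the isolable mesylate F4 (MsCl, Et3N, CH2Cl2, −20 °C). F4 is then displaced with inversion by the preformed potassium phenoxide of 10 (K2CO3, DMF, rt), a classical sulfonate displacement that no longer depends on the phosphonium intermediate.

**Further compounds**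

F1 | step 14 | 2-hydroxy-6-(methoxymethoxy)-4-{(S)-[(3aR,5S,6aR)-2-oxohexahydrofuro[3,2-b]furan-5-yl](phenyl)methoxy}benzaldehyde | O=C1C[C@H]2O[C@H]([C@@H](Oc3cc(OCOC)c(C=O)c(O)c3)c3ccccc3)C[C@H]2O1
F2 | step 14 | 1-[2-hydroxy-6-(methoxymethoxy)-4-{(S)-[(3aR,5S,6aR)-2-oxohexahydrofuro[3,2-b]furan-5-yl](phenyl)methoxy}phenyl]-3-phenylprop-2-yn-1-ol (both carbinol epimers) | O=C1C[C@H]2O[C@H]([C@@H](Oc3cc(OCOC)c(C(O)C#Cc4ccccc4)c(O)c3)c3ccccc3)C[C@H]2O1
F3 | step 15 | (2S,4S)-5-(methoxymethoxy)-7-{(S)-[(3aR,5S,6aR)-2-oxohexahydrofuro[3,2-b]furan-5-yl](phenyl)methoxy}-2-phenylchroman-4-ol | O=C1C[C@H]2O[C@H]([C@@H](Oc3cc(OCOC)c4c(c3)O[C@H](c3ccccc3)C[C@@H]4O)c3ccccc3)C[C@H]2O1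
F4 | step 13 | (R)-[(3aR,5S,6aR)-2-oxohexahydrofuro[3,2-b]furan-5-yl](phenyl)methyl methanesulfonate | O=C1C[C@H]2O[C@H]([C@H](OS(C)(=O)=O)c3ccccc3)C[C@H]2O1
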